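**Plan**

- In the target, the retrosynthesis cuts first the C3'–C1'' bond between ring B and the prenyl chain (leaving a 3'-bromide), then O1–C2 of ring C, then C2–C3 of ring C.
- The O1–C2 cut rests on ring C itself: O1–C2(aryl)=C3(OH)–C4(=O) is the enol of a 2-arylchromane-3,4-dione. That dione is reached from the dibromide of a 2-benzylidenebenzofuran-3-one (aurone) when the ring oxygen moves from the carbon next to the carbonyl to the benzylic carbon.
- Forward: ring A and the five-membered ring are bought together as a benzofuranone and ring B is joined by aldol condensation. The three phenols are tosylated, bromine is added to the exocyclic alkene, and alkali expands the furanone to ring C. The prenyl chain is then joined at C3' by Suzuki coupling and the sulfonates are hydrolysed.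
- Bromine at C3' stands in for the prenyl group, whose alkene would not survive the bromination. Tosylates are used instead of esters so that ring A and the 4'-oxygen stay electron-poor while the ring expands.
- The target has no stereocentre and its alkene carries two identical methyl groups. The two stereocentres of the dibromide are transient and vanish in the ring expansion.

Key step: step 4

Assumption: Ts = 4-methylbenzenesulfonyl; the dibromide of step 3 is drawn as the racemic anti adduct, and any syn adduct formed beside it converges on the same flavonol because both centres are lost in step 4.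

**Route**

Step 1
Reactants: 1 4,6-dihydroxybenzofuran-3(2H)-one; 2 3-bromo-4-hydroxybenzaldehyde
Product: 3 (Z)-2-(3-bromo-4-hydroxybenzylidene)-4,6-dihydroxybenzofuran-3(2H)-one (3'-bromo-4,6,4'-trihydroxyaurone)
Conditions: KOH (50% aq), MeOH, 60 °C; then aq. HCl
Reagents that add atoms: none
Why: Aldol condensation with dehydration, in which the C2 methylene of 1 (acidified by the C3 carbonyl and O1) adds to the aldehyde and loss of water should give the conjugated benzylidene as its thermodynamically preferred Z isomer, with no stereocentre formed.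

Step 2
Reactants: 3 (Z)-3'-bromo-4,6,4'-trihydroxyaurone
Product: 4 (Z)-2-[3-bromo-4-(tosyloxy)benzylidene]-3-oxo-2,3-dihydrobenzofuran-4,6-diyl bis(4-methylbenzenesulfonate) (aurone tris-tosylate)
Conditions: TsCl, K2CO3, acetone, reflux
Reagents that add atoms: 4-methylbenzenesulfonyl chloride (TsCl), Cc1ccc(S(=O)(=O)Cl)cc1
Why: O-Sulfonylation of the three phenoxides under a carbonate base that does not add to the enone should give the tris-tosylate, whose sulfonyloxy groups withdraw electrons from both arenes, resist bromine and cold alkali, and are removable by hot alkali at the end.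

Step 3
Reactants: 4 aurone tris-tosylate
Product: 5 rac-(2R)-2-bromo-2-{(S)-bromo[3-bromo-4-(tosyloxy)phenyl]methyl}-3-oxo-2,3-dihydrobenzofuran-4,6-diyl bis(4-methylbenzenesulfonate) (aurone dibromide)
Conditions: Br2, CHCl3, 0 °C → rt, dark
Reagents that add atoms: bromine, BrBr
Why: Electrophilic addition of bromine to the exocyclic enol-ether alkene through a bromonium ion opened anti by bromide should set C2 and the benzylic carbon as the racemic (2R*,αS*) pair, while every arene is deactivated by a sulfonyloxy or sulfonyl group so that ring bromination does not compete.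

Step 4
Reactants: 5 aurone dibromide
Product: 9 2-[3-bromo-4-(tosyloxy)phenyl]-3-hydroxy-4-oxo-4H-chromene-5,7-diyl bis(4-methylbenzenesulfonate) (3'-bromokaempferol 5,7,4'-tris-tosylate), via hemiketal 6 (not isolated), via bromo diketone 7 (not isolated), via chromane-3,4-dione 8 (not isolated)
Conditions: KOH (4 equiv, aq), EtOH–THF, 0 °C → rt, Ar; then AcOH
Reagents that add atoms: potassium hydroxide, [K+].[OH-]
Why: This is the Auwers flavonol synthesis, the alkali-induced ring expansion of an aurone dibromide. Hydroxide replaces the bromide on the furanone carbon C2, which as an α-bromo ether and α-bromo ketone is the most labile of the C–Br bonds, and hemiketal 6 collapses to the 1,2-diketone 7 with release of the ring A phenoxide. That phenoxide displaces the benzylic bromide, now alpha to a ketone, in a 6-exo-tet closure that forms O1–C2 of ring C, and chromane-3,4-dione 8 enolises to 9. No stereocentre remains, since the two centres of 5 and C2 of 8 all end trigonal, so nothing has to be controlled. The step needs substitution at the furanone carbon to outrun base-induced loss of HBr or of both bromines, and six-ring closure to outrun return to the five-ring hemiketal; the sulfonyloxy groups at C4 and C6 keep the C3 carbonyl from becoming a vinylogous carboxylate and make the ring A oxygen a good leaving group, while loss of bromide and aromatising enolisation make the six-ring closure irreversible. The 4'-sulfonate is hydrolysed only slowly by cold alkali, so no 4'-phenoxide arises that could expel the benzylic bromide as a para-quinone methide for the solvent to trap.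

Step 5
Reactants: 9 3'-bromokaempferol 5,7,4'-tris-tosylate; 10 4,4,5,5-tetramethyl-2-(3-methylbut-2-en-1-yl)-1,3,2-dioxaborolane (prenylboronic acid pinacol ester)
Product: 11 3-hydroxy-2-[3-(3-methylbut-2-en-1-yl)-4-(tosyloxy)phenyl]-4-oxo-4H-chromene-5,7-diyl bis(4-methylbenzenesulfonate)
Conditions: Pd(OAc)2 (cat.), t-BuXPhos, K3PO4 (aq), THF, 40 °C
Reagents that add atoms: none
Why: Suzuki–Miyaura coupling in which the aryl bromide, activated by the ortho sulfonyloxy group, adds to zerovalent palladium and the bulky di-tert-butylbiarylphosphine should let the allylpalladium intermediate settle at its primary terminus before reductive elimination, giving the linear 3-methylbut-2-enyl isomer, with the aryl tosylates inert to this catalyst at 40 °C and the 3-hydroxyl carried as its potassium salt.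

Step 6
Reactants: 11 prenylated tris-tosylate
Product: 12 isolicoflavonol, 3,5,7-trihydroxy-2-[4-hydroxy-3-(3-methylbut-2-en-1-yl)phenyl]-4H-chromen-4-one
Conditions: KOH (aq), 1,4-dioxane, 70 °C, Ar; then AcOH
Reagents that add atoms: none
Why: Alkaline hydrolysis of aryl sulfonates by attack of hydroxide at sulfur with S–O cleavage should free the 5- and 7-hydroxyls first (vinylogous mixed anhydrides) and the 4'-hydroxyl on warming, the prenyl alkene being inert to base, the absence of alcohol excluding alkylating sulfonate esters, and the acetic acid quench avoiding chroman formation from the ortho-prenylphenol.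

**Compound list**

1 | 4,6-dihydroxybenzofuran-3(2H)-one | O=C1COc2cc(O)cc(O)c12 | starting material
2 | 3-bromo-4-hydroxybenzaldehyde | O=Cc1ccc(O)c(Br)c1 | starting material
3 | (Z)-2-(3-bromo-4-hydroxybenzylidene)-4,6-dihydroxybenzofuran-3(2H)-one | O=C1/C(=C/c2ccc(O)c(Br)c2)Oc2cc(O)cc(O)c12 | intermediate
4 | (Z)-2-[3-bromo-4-(tosyloxy)benzylidene]-3-oxo-2,3-dihydrobenzofuran-4,6-diyl bis(4-methylbenzenesulfonate) | O=C1/C(=C/c2ccc(OS(=O)(=O)c3ccc(C)cc3)c(Br)c2)Oc2cc(OS(=O)(=O)c3ccc(C)cc3)cc(OS(=O)(=O)c3ccc(C)cc3)c12 | intermediate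
5 | rac-(2R)-2-bromo-2-{(S)-bromo[3-bromo-4-(tosyloxy)phenyl]methyl}-3-oxo-2,3-dihydrobenzofuran-4,6-diyl bis(4-methylbenzenesulfonate), one enantiomer drawn | O=C1c2c(OS(=O)(=O)c3ccc(C)cc3)cc(OS(=O)(=O)c3ccc(C)cc3)cc2O[C@]1(Br)[C@@H](Br)c1ccc(OS(=O)(=O)c2ccc(C)cc2)c(Br)c1 | intermediate
6 | 2-{(S*)-bromo[3-bromo-4-(tosyloxy)phenyl]methyl}-2-hydroxy-3-oxo-2,3-dihydrobenzofuran-4,6-diyl bis(4-methylbenzenesulfonate), hemiketal, both C2 epimers, racemic (not isolated) | O=C1c2c(OS(=O)(=O)c3ccc(C)cc3)cc(OS(=O)(=O)c3ccc(C)cc3)cc2OC1(O)[C@@H](Br)c1ccc(OS(=O)(=O)c2ccc(C)cc2)c(Br)c1 | intermediate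
7 | (3S*)-3-bromo-3-[3-bromo-4-(tosyloxy)phenyl]-1-[2-hydroxy-4,6-bis(tosyloxy)phenyl]propane-1,2-dione, racemic, present as its phenoxide (not isolated) | O=C(C(=O)[C@@H](Br)c1ccc(OS(=O)(=O)c2ccc(C)cc2)c(Br)c1)c1c(O)cc(OS(=O)(=O)c2ccc(C)cc2)cc1OS(=O)(=O)c1ccc(C)cc1 | intermediate
8 | (2R*)-2-[3-bromo-4-(tosyloxy)phenyl]-5,7-bis(tosyloxy)chromane-3,4-dione, racemic (not isolated) | O=C1C(=O)[C@@H](c2ccc(OS(=O)(=O)c3ccc(C)cc3)c(Br)c2)Oc2cc(OS(=O)(=O)c3ccc(C)cc3)cc(OS(=O)(=O)c3ccc(C)cc3)c12 | intermediate
9 | 2-[3-bromo-4-(tosyloxy)phenyl]-3-hydroxy-4-oxo-4H-chromene-5,7-diyl bis(4-methylbenzenesulfonate) | O=c1c(O)c(-c2ccc(OS(=O)(=O)c3ccc(C)cc3)c(Br)c2)oc2cc(OS(=O)(=O)c3ccc(C)cc3)cc(OS(=O)(=O)c3ccc(C)cc3)c12 | intermediate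
10 | 4,4,5,5-tetramethyl-2-(3-methylbut-2-en-1-yl)-1,3,2-dioxaborolane | CC(C)=CCB1OC(C)(C)C(C)(C)O1 | starting material
11 | 3-hydroxy-2-[3-(3-methylbut-2-en-1-yl)-4-(tosyloxy)phenyl]-4-oxo-4H-chromene-5,7-diyl bis(4-methylbenzenesulfonate) | CC(C)=CCc1cc(-c2oc3cc(OS(=O)(=O)c4ccc(C)cc4)cc(OS(=O)(=O)c4ccc(C)cc4)c3c(=O)c2O)ccc1OS(=O)(=O)c1ccc(C)cc1 | intermediate
12 | isolicoflavonol | CC(C)=CCc1cc(-c2oc3cc(O)cc(O)c3c(=O)c2O)ccc1O | target

**Totals**

Total step count: 6. Longest linear sequence: 6 steps (1 → 3 → 4 → 5 → 9 → 11 → 12).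

**Steps most likely to fail**

Step 4. Hydroxide may remove HBr across the furanone carbon and the benzylic carbon, or strip both bromines, faster than it substitutes at the furanone carbon, so that material drains back into the aurone series. Partial sulfonate hydrolysis during the reaction would make this worse by turning ring A into a donor. The fallback builds ring C by oxidative cyclisation of a chalcone and needs no furanone; it sets out from 2. Protection with MOMCl and i-Pr2NEt in CH2Cl2 should give 3-bromo-4-(methoxymethoxy)benzaldehyde F1. Claisen–Schmidt condensation of this aldehyde with purchased 1-[2-hydroxy-4,6-bis(methoxymethoxy)phenyl]ethanone (KOH, EtOH, rt) should give (E)-3-[3-bromo-4-(methoxymethoxy)phenyl]-1-[2-hydroxy-4,6-bis(methoxymethoxy)phenyl]prop-2-en-1-one F2. Algar–Flynn–Oyamada oxidation (H2O2, NaOH, MeOH, 0 °C) should close ring C with the 3-hydroxyl in place, giving 2-[3-bromo-4-(methoxymethoxy)phenyl]-3-hydroxy-5,7-bis(methoxymethoxy)-4H-chromen-4-one F3. Suzuki coupling with 10 under the conditions of step 5 should give 3-hydroxy-5,7-bis(methoxymethoxy)-2-[4-(methoxymethoxy)-3-(3-methylbut-2-en-1-yl)phenyl]-4H-chromen-4-one F4. HCl in MeOH at 40 °C then removes the three acetals, and the fallback comes back to the route at 12.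

Step 5. The five-carbon unit may be delivered through its tertiary carbon, so that the 1,1-dimethylallyl isomer forms beside or in place of the prenyl compound. The fallback sets out from 9 and installs the chain in two stages that leave no regiochemical choice. Suzuki coupling with allylboronic acid pinacol ester (PdCl2(dppf), K3PO4 (aq), THF, 60 °C), whose allyl group has two equivalent termini, should give 2-[3-allyl-4-(tosyloxy)phenyl]-3-hydroxy-4-oxo-4H-chromene-5,7-diyl bis(4-methylbenzenesulfonate) F5. Cross-metathesis with excess 2-methyl-2-butene (second-generation Grubbs catalyst RuCl2(=CHPh)(H2IMes)(PCy3), CH2Cl2, 40 °C) should exchange the terminal CH2 for CMe2, and the fallback comes back to the route at 11.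

Step 6. Hydrolysis of the 4'-sulfonate, flanked by the prenyl chain, may be slow, and during prolonged heating in alkali the electron-rich flavonolate may be degraded by traces of oxygen. The fallback moves the alkaline deprotection ahead of the coupling and finishes under acetal protection; it sets out from 9, where the 4'-sulfonate lies next to bromine and should hydrolyse more readily. KOH (aq), 1,4-dioxane, 70 °C under Ar, then AcOH, should give 3'-bromokaempferol F6. MOMCl and i-Pr2NEt in CH2Cl2 should protect the 3-, 7- and 4'-hydroxyls and leave the chelated 5-hydroxyl free, giving 2-[3-bromo-4-(methoxymethoxy)phenyl]-5-hydroxy-3,7-bis(methoxymethoxy)-4H-chromen-4-one F7. Suzuki coupling with 10 as in step 5 should give 5-hydroxy-3,7-bis(methoxymethoxy)-2-[4-(methoxymethoxy)-3-(3-methylbut-2-en-1-yl)phenyl]-4H-chromen-4-one F8. HCl in MeOH at 40 °C removes the acetals, and the fallback comes back to the route at 12.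

**Further compounds**

F1 | step 4 | 3-bromo-4-(methoxymethoxy)benzaldehyde | O=Cc1ccc(OCOC)c(Br)c1
F2 | step 4 | (E)-3-[3-bromo-4-(methoxymethoxy)phenyl]-1-[2-hydroxy-4,6-bis(methoxymethoxy)phenyl]prop-2-en-1-one | O=C(/C=C/c1ccc(OCOC)c(Br)c1)c1c(O)cc(OCOC)cc1OCOC
F3 | step 4 | 2-[3-bromo-4-(methoxymethoxy)phenyl]-3-hydroxy-5,7-bis(methoxymethoxy)-4H-chromen-4-one | O=c1c(O)c(-c2ccc(OCOC)c(Br)c2)oc2cc(OCOC)cc(OCOC)c12
F4 | step 4 | 3-hydroxy-5,7-bis(methoxymethoxy)-2-[4-(methoxymethoxy)-3-(3-methylbut-2-en-1-yl)phenyl]-4H-chromen-4-one | CC(C)=CCc1cc(-c2oc3cc(OCOC)cc(OCOC)c3c(=O)c2O)ccc1OCOC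
F5 | step 5 | 2-[3-allyl-4-(tosyloxy)phenyl]-3-hydroxy-4-oxo-4H-chromene-5,7-diyl bis(4-methylbenzenesulfonate) | C=CCc1cc(-c2oc3cc(OS(=O)(=O)c4ccc(C)cc4)cc(OS(=O)(=O)c4ccc(C)cc4)c3c(=O)c2O)ccc1OS(=O)(=O)c1ccc(C)cc1
F6 | step 6 | 3'-bromokaempferol, 2-(3-bromo-4-hydroxyphenyl)-3,5,7-trihydroxy-4H-chromen-4-one | O=c1c(O)c(-c2ccc(O)c(Br)c2)oc2cc(O)cc(O)c12
F7 | step 6 | 2-[3-bromo-4-(methoxymethoxy)phenyl]-5-hydroxy-3,7-bis(methoxymethoxy)-4H-chromen-4-one | O=c1c(OCOC)c(-c2ccc(OCOC)c(Br)c2)oc2cc(OCOC)cc(O)c12
F8 | step 6 | 5-hydroxy-3,7-bis(methoxymethoxy)-2-[4-(methoxymethoxy)-3-(3-methylbut-2-en-1-yl)phenyl]-4H-chromen-4-one | CC(C)=CCc1cc(-c2oc3cc(OCOC)cc(O)c3c(=O)c2OCOC)ccc1OCOC
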